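## Structural features

Norspiculoic acid A is a hydrindenone: a cyclohexene (ring A, C1–C6) trans-fused through C5–C6 to a cyclopentanone (ring B, C5–C9, carbonyl at C8). The difficulty lies in ring A, where C3 (ethyl, E-styryl) and C4 (ethyl, carboxyl) are neighbouring quaternary stereocentres with their ethyl groups cis, and C4 is bonded to the ring-fusion carbon C5. There are six stereocentres (C3, C4, C5, C6, C7, C9). C5 and C6 are trans, and the methyl-bearing carbons C7 and C9 flank the ketone, each trans to its ring-fusion neighbour, so both can be corrected by enolisation. Fragile points are these two epimerisable centres, the neopentyl carboxyl group (its esters resist acyl substitution, and strong acid can lactonise it onto the C1=C2 or styryl alkene) and the styrene. The C1=C2 alkene is trisubstituted, with ethyl on C1 and the CH (C2) bonded to quaternary C3. The feature the key step uses is that both the ring bond C3–C2 and the styryl group leave C3 through sp2 carbons: C3 can be built carrying two identical vinyl groups, one of which closes ring A onto a but-1-en-2-yl group on C6 while the other is arylated later.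

## Logic of the disconnections

25 ⇒ 24. The O–CH3 bond of an ester is cut. The carboxyl group is masked through the cuprate and palladium steps so that a carboxylate cannot attack the neighbouring vinyl group during arylation. The forward step must attack the methyl carbon, because the carbonyl carbon on C4 is shielded.

24 ⇒ 22 + 23. The styryl C(sp2)–aryl bond is cut. This leaves a plain vinyl group on C3, identical to the one used for ring closure. The forward arylation must be terminal and E-selective on a hindered monosubstituted alkene and must ignore the ring alkene.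

22 ⇒ 21. The C1=C2 double bond is cut. Ring A opens, C3 ceases to be a stereocentre (two like vinyl groups), and what remains is a cyclopentanone carrying all other stereocentres. The forward step must join two hindered alkenes and choose one of two diastereotopic vinyl groups.

21 ⇒ 17 + 18. The C6–alkenyl and C7–CH3 bonds are cut. Both trans relationships on ring B come from one conjugate addition with enolate methylation, anti to the bulky C5 substituent. Adding the butenyl group last keeps C6 and C7 unsubstituted during the rearrangement and avoids an early cyclopentenone with a doubly allylic, base-labile hydrogen at C6. The forward step needs a cuprate to add beside a very bulky group.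

17 ⇒ 15. The C6=C7 alkene is traced back to a C6 silyloxy group (β-elimination) and the ester methyl to the acid. The silyloxy group is both the latent enone and the control element for C5. The elimination must not move the alkene toward C5.

15 ⇒ 12. The C3–C4 bond is cut as a [3,3] shift of an ester enolate. Only a concerted intramolecular process can join two fully substituted carbons. Because the allyl partner is a symmetric dienyl unit, C3 is not stereogenic and only C4 has to be controlled. The forward step needs face selection at the ketene acetal from C5 and a masked ketone.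

12 ⇒ 6 + 9. The C4–C5 bond is cut (conjugate addition) together with the O–Si bond. Side chain and ring are joined convergently, anti to the C6 silyloxy group, so the absolute configuration of C5 comes from the chiral pool. The forward step needs 1,4- rather than 1,2-addition, and trapping of the regiodefined enolate.

9 ⇒ 8 ⇒ 7. The C9–CH3 bond is cut (cross-coupling of an α-iodo enone). The methyl group must be on the enone before the conjugate addition, because the enol ether C8=C9(CH3) is the screen used in the rearrangement. Enantiopure 7 is chosen as the source of chirality; an achiral enone lacking the silyloxy group would need a catalytic asymmetric alkenyl addition to an α-substituted enone, for which there is little to build on.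

6 ⇒ 4 + 5, and 4 ⇒ 3 ⇒ 1 + 2. The ester C–O bond, then the alcohol oxidation level, then the bond between the vinyl group and C3 of the dienoate are cut. This leads to 1 and 2. The carbocupration needs only conjugate regiochemistry, since either alkene geometry gives the same C3 later.

## Other disconnections considered

Alternative 1: The cut is the C5–C6 bond of ring B. In the forward direction the cross-conjugated tetraenone A1 is activated by an acid (BF3·OEt2 for racemic work, a chiral N-triflylphosphoramide for the asymmetric version), the pentadienyl cation closes by conrotatory 4π electrocyclisation, and Et3SiH reduces the oxyallyl cation to the C2-symmetric cyclopentanone A2.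
- In its favour: one step makes ring B and the trans C5/C6 relationship by orbital symmetry. A1 is achiral and cheap. The two butenyl groups of A2 are homotopic, so converting one of them cannot give regioisomers.
- Against it here: the β-carbons of A1 carry vinyl groups, which spread the charge into the side arms and open polymerisation and other closures. High enantioselectivity in such closures is established for dienones polarised by a heteroatom or ester group, not for alkyl- and alkenyl-substituted ones. A2 is also still far from the target: one butenyl group must become the 1-carboxypropyl chain (hydroboration and two oxidations, stopped statistically at mono-conversion), and the Claisen rearrangement and metathesis of the chosen plan are still needed, now with C6 already substituted and C8 not regioselectively masked.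
- Comparison: on structure it addresses only ring B, which the chosen plan gets from two routine anti additions. On mechanism it is the better on the C5/C6 relationship (one pericyclic step instead of two diastereoselective additions), and the equal on the source of absolute configuration only if the catalyst performs. On step economy it replaces steps 4–6 and 8–9 by about as many operations with lower throughput.

Alternative 2: The cut is the C6–C7 bond. Rh2(OAc)4 decomposes the diazoketone A3, and the carbenoid carbon (C7) inserts into the equatorial allylic C6–H bond to give the trans-fused keto ester A4; C7 is methylated afterwards.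
- In its favour: ring B is closed last on a complete ring A, so no group selection at C3 is needed and the styryl group is already in place; on these two counts it is the better plan. Cyclopentanone formation by 1,5-insertion is dependable and the allylic C–H bond is activated. The endgame (methylation, ester cleavage) is as short as that of the chosen plan, an equal point.
- Against it: the real difficulty (C3, C4 and C5 on a cyclohexene, plus C9 on the side chain) is untouched by the key step and needs a separate solution. The carbenoid sits next to the C1=C2 alkene, where cyclopropanation normally outruns insertion, and it can reach C–H bonds of the C4 ethyl group. Trans fusion requires insertion into the equatorial C–H bond, while the cis-fused ring is usually easier. Diazoketones add hazard.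
- Comparison: the chosen plan closes ring A with a catalyst that recognises only alkenes, whereas this one needs one C–H bond out of several and must spare two alkenes. Step economy cannot favour it, because A3 still needs a full synthesis of the quaternary pair.

Alternative 3: The cut removes C2–C3 and C4–C5. The 2-ethoxy diene A5 and 2,3-diethylmaleic anhydride A6 combine in a Diels–Alder reaction under high pressure to give the tricyclic adduct A7.
- In its favour: both quaternary carbons arise in one step and their cis-diethyl relationship is copied from the alkene of A6. On this point it is better than the chosen plan, which needs a face-selective rearrangement and a group-selective metathesis. C5 is set at the same time, anti to the C9 methyl group, and the route is convergent.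
- Against it: a tetrasubstituted anhydride is among the least reactive dienophiles and must bond to a ring carbon of the diene, so very high pressure is needed and the acid-sensitive enol ether may not survive. The endo/exo orientation, which decides whether ethyl or carbonyl on C4 is cis to H5, has no clear bias. After A7 the two anhydride carbonyls must be told apart (one reduced and olefinated to the E-styryl group, one kept as the acid), the enol ether turned into the ethyl-substituted C1=C2 alkene (ketone, enol triflate, cross-coupling), the C6 centre set, C7 methylated and the ketal removed.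
- Comparison: structurally it solves C3/C4 best. Mechanistically it depends on a cycloaddition of doubtful rate where the chosen plan uses intramolecular steps that tolerate congestion. The roughly ten operations after A7 make it clearly longer than the chosen route, which needs ten steps in its longest line from first starting material to target.

Key step: step 10

Remark: (4R)-4-{[tert-butyl(dimethyl)silyl]oxy}cyclopent-2-en-1-one, ethyl pent-2-ynoate, vinylmagnesium bromide and methylzinc chloride are taken as commercial; locants C1–C9 are those of the target skeleton, and every stereocentre that 21 and 22 share with 25 carries the configuration it has in 25.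

## Route

Step 1
Reactants: 1 ethyl pent-2-ynoate; 2 ethenylmagnesium bromide (vinylmagnesium bromide)
Product: 3 ethyl (2E)-3-ethylpenta-2,4-dienoate
Conditions: CH2=CHMgBr (2.2 equiv), CuI (1.1 equiv), THF, −78 °C; aq. NH4Cl, −78 °C
Reagents that add atoms: none
Why: Conjugate syn carbocupration of an alkynoate by a vinylcuprate; cold protonation keeps the alkenylcopper configuration and gives the 2E diene ester. The alkene geometry is not critical, because both alkene ends of this unit finish as the two vinyl groups on C3.

Step 2
Reactants: 3 ethyl (2E)-3-ethylpenta-2,4-dienoate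
Product: 4 (2E)-3-ethylpenta-2,4-dien-1-ol
Conditions: iBu2AlH (2.2 equiv), CH2Cl2, −78 → 0 °C; aq. KNaC4H4O6 (potassium sodium tartrate)
Reagents that add atoms: none
Why: 1,2-Reduction of a conjugated ester by a dialkylaluminium hydride gives the allylic alcohol and leaves the diene untouched.

Step 3
Reactants: 4 (2E)-3-ethylpenta-2,4-dien-1-ol; 5 butanoyl chloride
Product: 6 (2E)-3-ethylpenta-2,4-dien-1-yl butanoate
Conditions: pyridine, DMAP (cat.), CH2Cl2, 0 °C
Reagents that add atoms: none
Why: Acylation of a primary allylic alcohol by an acid chloride under nucleophilic catalysis.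

Step 4
Reactants: 7 (4R)-4-{[tert-butyl(dimethyl)silyl]oxy}cyclopent-2-en-1-one
Product: 8 (4R)-4-{[tert-butyl(dimethyl)silyl]oxy}-2-iodocyclopent-2-en-1-one
Conditions: I2 (1.5 equiv), pyridine–CH2Cl2 (1:1), 0 → 23 °C
Reagents that add atoms: iodine, II
Why: α-Iodination of a cyclic enone by conjugate addition of pyridine, iodination of the enolate and elimination; the silyloxy-bearing stereocentre is not involved.

Step 5
Reactants: 8 (4R)-4-{[tert-butyl(dimethyl)silyl]oxy}-2-iodocyclopent-2-en-1-one
Product: 9 (4R)-4-{[tert-butyl(dimethyl)silyl]oxy}-2-methylcyclopent-2-en-1-one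
Conditions: MeZnCl (1.5 equiv), Pd(PPh3)4 (5 mol %), THF, 23 °C
Reagents that add atoms: methylzinc chloride, C[Zn]Cl
Why: Negishi cross-coupling of an α-iodo enone; the neutral conditions keep the γ-silyloxy enone from eliminating.

Step 6
Reactants: 6 (2E)-3-ethylpenta-2,4-dien-1-yl butanoate; 9 (4R)-4-{[tert-butyl(dimethyl)silyl]oxy}-2-methylcyclopent-2-en-1-one
Product: 12 (2E)-3-ethylpenta-2,4-dien-1-yl (2RS)-2-[(1R,5R)-5-{[tert-butyl(dimethyl)silyl]oxy}-2-methyl-3-[(triethylsilyl)oxy]cyclopent-2-en-1-yl]butanoate, via ester lithium enolate 10 (not isolated), via adduct lithium enolate 11 (not isolated)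
Conditions: LiN(iPr)2 (1.1 equiv), THF, −78 °C; 6; then 9, −78 → −40 °C; Et3SiCl (1.3 equiv), Et3N, −78 → 0 °C
Reagents that add atoms: chlorotriethylsilane, CC[Si](Cl)(CC)CC
Why: Michael addition of an ester lithium enolate to a cyclopentenone; any 1,2-adduct reverts on warming and the conjugate adduct collects as the more stable ketone enolate, which is then O-silylated. The nucleophile enters C5 anti to the C6 silyloxy group, which fixes C5; the enol ether masks the ketone and puts the C9 methyl group in the ring plane. C4 forms as a mixture that step 7 erases.

Step 7
Reactants: 12 (2E)-3-ethylpenta-2,4-dien-1-yl (2RS)-2-[(1R,5R)-5-{[tert-butyl(dimethyl)silyl]oxy}-2-methyl-3-[(triethylsilyl)oxy]cyclopent-2-en-1-yl]butanoate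
Product: 15 (2S)-2-[(1S,5R)-5-{[tert-butyl(dimethyl)silyl]oxy}-2-methyl-3-oxocyclopentyl]-3-ethenyl-2,3-diethylpent-4-enoic acid (methyl-bearing ring carbon C9 not yet set), via silyl ketene acetal 13 (not isolated), via rearranged trimethylsilyl ester 14 (not isolated)
Conditions: LiN(iPr)2 (1.5 equiv), Me3SiCl–Et3N (premixed), THF, −78 → 23 °C, then 60 °C; 1 M HCl, THF, 0 °C
Reagents that add atoms: none
Why: Ireland–Claisen rearrangement: ketene acetal 13 shifts [3,3] and joins C4 to the ethyl-bearing terminus of the dienyl unit; both alkene ends become vinyl groups, so C3 is not stereogenic and neither ketene-acetal geometry nor chair/boat choice can change the product. C4 is set by face selection: C5–H eclipses the ketene-acetal double bond (allylic 1,3-strain), the C9 flank is screened by the in-plane vinylic methyl group of the enol ether, and bonding on the C6 flank, which offers only C6–H, gives (S)-C4. Dilute acid then cleaves the silyl ester and the enol ether; C9 is left unset, and premature loss of silanol would only anticipate step 8.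

Step 8
Reactants: 15 (2S)-2-[(1S,5R)-5-{[tert-butyl(dimethyl)silyl]oxy}-2-methyl-3-oxocyclopentyl]-3-ethenyl-2,3-diethylpent-4-enoic acid
Product: 17 methyl (2S)-3-ethenyl-2,3-diethyl-2-[(1S,5R)-5-methyl-4-oxocyclopent-2-en-1-yl]pent-4-enoate, via enone acid 16 (not isolated)
Conditions: DBU (3 equiv), MeCN, 0 → 23 °C; then MeI (2 equiv), 23 °C
Reagents that add atoms: iodomethane, CI
Why: E1cB loss of silanolate from the β-silyloxy ketone gives the cyclopentenone, and the same base equilibrates C9 so that its methyl group is trans to the bulky C5 substituent. The amidinium carboxylate is then O-methylated by SN2, which is indifferent to the hindrance at C4. Should the carboxylate add reversibly to C6 of the enone, the same base reopens the lactone by the E1cB path and the methylation removes the open form.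

Step 9
Reactants: 17 methyl (2S)-3-ethenyl-2,3-diethyl-2-[(1S,5R)-5-methyl-4-oxocyclopent-2-en-1-yl]pent-4-enoate; 18 2-bromobut-1-ene
Product: 21 methyl (2S)-2-[(1S,2S,3R,5R)-2-(but-1-en-2-yl)-3,5-dimethyl-4-oxocyclopentyl]-3-ethenyl-2,3-diethylpent-4-enoate, via but-1-en-2-ylmagnesium bromide 19 (not isolated), via bromomagnesium enolate 20 (not isolated)
Conditions: 18, Mg, THF, 40 °C; CuBr·SMe2 (0.5 equiv per RMgBr), THF, −40 °C; 17, −78 → −40 °C; MeI (5 equiv), DMPU, −40 → 0 °C
Reagents that add atoms: iodomethane, CI
Why: Conjugate addition of a magnesium dialkenylcuprate followed by C-methylation of the enolate (three-component coupling): the alkenyl group enters C6 anti to the bulky C5 substituent and the methyl group enters C7 anti to the new alkenyl group, giving the all-trans ring B. C7 is in any case epimerisable to the trans arrangement, and the hindered ester and the vinyl groups are inert to the cuprate at low temperature.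

Step 10
Reactants: 21 methyl (2S)-2-[(1S,2S,3R,5R)-2-(but-1-en-2-yl)-3,5-dimethyl-4-oxocyclopentyl]-3-ethenyl-2,3-diethylpent-4-enoate
Product: 22 methyl (1R,3R,3aS,4S,5R,7aS)-5-ethenyl-4,5,7-triethyl-1,3-dimethyl-2-oxo-2,3,3a,4,5,7a-hexahydro-1H-indene-4-carboxylate
Conditions: RuCl2(H2IMes)(=CH–C6H4-2-OiPr) (second-generation Hoveyda–Grubbs catalyst, 10 mol %), toluene, 0.005 M, 80 °C, argon sparge
Reagents that add atoms: none
Why: Ring-closing alkene metathesis through a metallacyclobutane: the ruthenium alkylidene exchanges onto one of the vinyl groups on C3, adds [2+2] to the 1,1-disubstituted alkene on C6, and cycloreverts to the C1=C2 alkene, with loss of ethene making the closure irreversible. The closest known reaction type is the desymmetrising ring-closing metathesis of prochiral trienes that creates a quaternary stereocentre beside the new ring alkene. Ring A closes as a six-membered ring with an endocyclic trisubstituted alkene; because the two chains on C5 and C6 are trans, it can form only as the trans-fused half-chair, in which the C4 ethyl group is axial and the ester equatorial. C3 becomes stereogenic here, and its configuration is decided by which diastereotopic vinyl group reacts: in the favoured half-chair the C3 ethyl group is pseudo-equatorial and the spectator vinyl group pseudo-axial, anti to the axial C4 ethyl group, where its only syn-axial neighbour is H5, whereas the other closure forces an ethyl group into that site with its methyl end against the C4 ester or over the ring. Loading of the catalyst on either vinyl group is reversible relative to cyclisation, so the product ratio reflects only this difference between the two cyclisation transition states (Curtin–Hammett). The step needs group selectivity between the two vinyl groups, which rests on this modest conformational bias and is the least secure point, and chemoselectivity, which rests on high dilution, the quaternary carbons holding the alkenes together, and the tolerance of ruthenium carbenes for ketone and ester. A phosphine-free second-generation catalyst is chosen because both reacting alkenes are hindered.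

Step 11
Reactants: 22 methyl (1R,3R,3aS,4S,5R,7aS)-5-ethenyl-4,5,7-triethyl-1,3-dimethyl-2-oxo-2,3,3a,4,5,7a-hexahydro-1H-indene-4-carboxylate; 23 iodobenzene
Product: 24 methyl (1R,3R,3aS,4S,5R,7aS)-4,5,7-triethyl-1,3-dimethyl-2-oxo-5-[(E)-2-phenylethenyl]-2,3,3a,4,5,7a-hexahydro-1H-indene-4-carboxylate
Conditions: Pd(OAc)2 (10 mol %), Bu4NCl (1 equiv), NaHCO3 (2.5 equiv), DMF, 80 °C
Reagents that add atoms: none
Why: Mizoroki–Heck arylation under ligand-free phase-transfer conditions: phenylpalladium iodide adds across the only monosubstituted alkene with phenyl on the terminal carbon, and since C3 is quaternary the only β-hydrogens are the benzylic ones, so syn elimination gives the E-styryl group. The trisubstituted ring alkene is too hindered to insert.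

Step 12
Reactants: 24 methyl (1R,3R,3aS,4S,5R,7aS)-4,5,7-triethyl-1,3-dimethyl-2-oxo-5-[(E)-2-phenylethenyl]-2,3,3a,4,5,7a-hexahydro-1H-indene-4-carboxylate
Product: 25 norspiculoic acid A, (1R,3R,3aS,4S,5R,7aS)-4,5,7-triethyl-1,3-dimethyl-2-oxo-5-[(E)-2-phenylethenyl]-2,3,3a,4,5,7a-hexahydro-1H-indene-4-carboxylic acid
Conditions: LiI (10 equiv), pyridine, 115 °C; 1 M HCl
Reagents that add atoms: none
Why: Nucleophilic demethylation: iodide attacks the ester methyl group by SN2, so the shielding of the C4 carbonyl carbon does not matter, and acidification frees the acid. C7 and C9 already hold their stable trans arrangements, so the hot, weakly basic medium cannot change them.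

## Compound list

1 | ethyl pent-2-ynoate | CCC#CC(=O)OCC | starting material
2 | ethenylmagnesium bromide | C=C[Mg]Br | starting material
3 | ethyl (2E)-3-ethylpenta-2,4-dienoate | CCOC(=O)/C=C(CC)/C=C | intermediate
4 | (2E)-3-ethylpenta-2,4-dien-1-ol | OC/C=C(CC)/C=C | intermediate
5 | butanoyl chloride | CCCC(=O)Cl | starting material
6 | (2E)-3-ethylpenta-2,4-dien-1-yl butanoate | CCCC(=O)OC/C=C(CC)/C=C | intermediate
7 | (4R)-4-{[tert-butyl(dimethyl)silyl]oxy}cyclopent-2-en-1-one | O=C1C=C[C@H](O[Si](C)(C)C(C)(C)C)C1 | starting material
8 | (4R)-4-{[tert-butyl(dimethyl)silyl]oxy}-2-iodocyclopent-2-en-1-one | O=C1C(I)=C[C@H](O[Si](C)(C)C(C)(C)C)C1 | intermediate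
9 | (4R)-4-{[tert-butyl(dimethyl)silyl]oxy}-2-methylcyclopent-2-en-1-one | CC1=C[C@H](O[Si](C)(C)C(C)(C)C)CC1=O | intermediate
10 | lithium enolate of 6 (enolate geometry open) | CCC=C(O[Li])OC/C=C(CC)/C=C | intermediate
11 | lithium enolate of the conjugate adduct (side chain on C5 trans to the C6 silyloxy group; C4 mixture) | CCC(C(=O)OC/C=C(CC)/C=C)[C@H]1[C@H](O[Si](C)(C)C(C)(C)C)CC(O[Li])=C1C | intermediate
12 | (2E)-3-ethylpenta-2,4-dien-1-yl (2RS)-2-[(1R,5R)-5-{[tert-butyl(dimethyl)silyl]oxy}-2-methyl-3-[(triethylsilyl)oxy]cyclopent-2-en-1-yl]butanoate | CCC(C(=O)OC/C=C(CC)/C=C)[C@H]1[C@H](O[Si](C)(C)C(C)(C)C)CC(O[Si](CC)(CC)CC)=C1C | intermediate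
13 | trimethylsilyl ketene acetal of 12 (geometry open) | CCC(=C(O[Si](C)(C)C)OC/C=C(CC)/C=C)[C@H]1[C@H](O[Si](C)(C)C(C)(C)C)CC(O[Si](CC)(CC)CC)=C1C | intermediate
14 | trimethylsilyl (2S)-2-[(1S,5R)-5-{[tert-butyl(dimethyl)silyl]oxy}-2-methyl-3-[(triethylsilyl)oxy]cyclopent-2-en-1-yl]-3-ethenyl-2,3-diethylpent-4-enoate | C=CC(CC)(C=C)[C@@](CC)(C(=O)O[Si](C)(C)C)[C@H]1[C@H](O[Si](C)(C)C(C)(C)C)CC(O[Si](CC)(CC)CC)=C1C | intermediate
15 | (2S)-2-[(1S,5R)-5-{[tert-butyl(dimethyl)silyl]oxy}-2-methyl-3-oxocyclopentyl]-3-ethenyl-2,3-diethylpent-4-enoic acid (C9 epimers) | C=CC(CC)(C=C)[C@@](CC)(C(=O)O)[C@H]1[C@H](O[Si](C)(C)C(C)(C)C)CC(=O)C1C | intermediate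
16 | (2S)-3-ethenyl-2,3-diethyl-2-[(1S,5R)-5-methyl-4-oxocyclopent-2-en-1-yl]pent-4-enoic acid | C=CC(CC)(C=C)[C@@](CC)(C(=O)O)[C@H]1C=CC(=O)[C@@H]1C | intermediate
17 | methyl (2S)-3-ethenyl-2,3-diethyl-2-[(1S,5R)-5-methyl-4-oxocyclopent-2-en-1-yl]pent-4-enoate | C=CC(CC)(C=C)[C@@](CC)(C(=O)OC)[C@H]1C=CC(=O)[C@@H]1C | intermediate
18 | 2-bromobut-1-ene | C=C(Br)CC | starting material
19 | but-1-en-2-ylmagnesium bromide | CCC(=C)[Mg]Br | intermediate
20 | bromomagnesium enolate of the butenyl adduct | C=CC(CC)(C=C)[C@@](CC)(C(=O)OC)[C@H]1[C@H](C(=C)CC)C=C(O[Mg]Br)[C@@H]1C | intermediate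
21 | methyl (2S)-2-[(1S,2S,3R,5R)-2-(but-1-en-2-yl)-3,5-dimethyl-4-oxocyclopentyl]-3-ethenyl-2,3-diethylpent-4-enoate | C=CC(CC)(C=C)[C@@](CC)(C(=O)OC)[C@H]1[C@H](C(=C)CC)[C@@H](C)C(=O)[C@@H]1C | intermediate
22 | methyl (1R,3R,3aS,4S,5R,7aS)-5-ethenyl-4,5,7-triethyl-1,3-dimethyl-2-oxo-2,3,3a,4,5,7a-hexahydro-1H-indene-4-carboxylate | CCC1=C[C@](C=C)(CC)[C@@](CC)(C(=O)OC)[C@H]2[C@H]1[C@@H](C)C(=O)[C@@H]2C | intermediate
23 | iodobenzene | Ic1ccccc1 | starting material
24 | methyl (1R,3R,3aS,4S,5R,7aS)-4,5,7-triethyl-1,3-dimethyl-2-oxo-5-[(E)-2-phenylethenyl]-2,3,3a,4,5,7a-hexahydro-1H-indene-4-carboxylate | CCC1=C[C@](/C=C/c2ccccc2)(CC)[C@@](CC)(C(=O)OC)[C@H]2[C@H]1[C@@H](C)C(=O)[C@@H]2C | intermediate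
25 | norspiculoic acid A | CCC1=C[C@](/C=C/c2ccccc2)(CC)[C@@](CC)(C(=O)O)[C@H]2[C@H]1[C@@H](C)C(=O)[C@@H]2C | target

## Step count and least certain steps

Total: 12 steps. Steps 1–3 make ester 6 and steps 4–5 make enone 9; the two branches meet in step 6, and steps 6–12 are common to both.

Longest linear sequence: 10 steps, from 1 to 25 (steps 1–3 and 6–12). The other branch, which starts at 7 and runs through steps 4 and 5, is one step shorter.

**Step 10 (key step).** The two vinyl groups may be discriminated poorly, because the steric difference between an ethyl and a vinyl group on C3 is small; a mixture of C3 epimers would then form, and initiation on the neopentyl-type vinyl groups may also be slow. Fallback (sets out from 3, comes back at 24): the aryl group is introduced first, so that C3 is already a stereocentre when ring A closes and only one vinyl group is left for the closure. Heck arylation of 3 with 23 should give ethyl (2E,4E)-3-ethyl-5-phenylpenta-2,4-dienoate F1; iBu2AlH reduction then gives (2E,4E)-3-ethyl-5-phenylpenta-2,4-dien-1-ol F2, and acylation with 5 gives (2E,4E)-3-ethyl-5-phenylpenta-2,4-dien-1-yl butanoate F3. F3 is taken through the chemistry of steps 6–9: conjugate addition to 9 with silyl trapping gives the silyl enol ether adduct F4, rearrangement and hydrolysis give the silyloxy keto acid F5, elimination and methylation give the enone ester F6, and cuprate addition with methyl trapping gives the styryl triene F7. In the rearrangement C3 and C4 now form together through the chair transition state; with the 2E dienol the ethyl group of the ketene acetal must stand cis to the dienyloxy group, which calls for enolisation in THF–DMPU. Ring-closing metathesis of F7 should engage the vinyl group in preference to the disubstituted styryl alkene and give 24 directly, so that step 11 falls away.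

**Step 7.** The allyl terminus may bond to the wrong face of the ketene acetal, because the C6 and C9 flanks differ only by a hydrogen against an in-plane methyl group; a C4 epimer mixture would result. Fallback (sets out from 6 and 9, comes back at 15): the screen is changed from an sp2 to an sp3 one. The adduct enolate 11 is protonated at −78 °C with 2,6-di-tert-butyl-4-methylphenol instead of being silylated; protonation from the face away from the side chain gives the ketone with the C9 methyl group cis to the side chain, (2E)-3-ethylpenta-2,4-dien-1-yl 2-[(1S,2S,5R)-5-{[tert-butyl(dimethyl)silyl]oxy}-2-methyl-3-oxocyclopentyl]butanoate F8. With 2.3 equiv LiN(iPr)2 and Me3SiCl the ketone is masked in the flask as its less substituted silyl enol ether and the ester becomes the ketene acetal, so that the cis methyl group stands directly over the C9 flank during the rearrangement. Hydrolysis gives 15 as its C9 epimer, which step 8 equilibrates.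

**Step 6.** Addition to the carbonyl group, or proton transfer from C7 followed by loss of the silyloxy group, may compete with conjugate addition. Fallback (sets out from 9, comes back at 12): a Mukaiyama–Michael addition that involves no basic enolate. 1,1-Bis[(triethylsilyl)oxy]but-1-ene F9 is prepared from butanoic acid with 2 equiv LiN(iPr)2 and Et3SiCl and adds to 9 under catalysis by Et3SiOTf with silyl transfer, giving the silyl ester–silyl enol ether F10. Aqueous NaHCO3 cleaves only the silyl ester to give the acid F11, which is esterified with 4 (EDC·HCl, DMAP) to give 12.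

**Step 9.** Conjugate addition beside the bulky C5 substituent may be slow, and methylation of the hindered enolate may be incomplete or multiple. Fallback (sets out from 17, comes back at 21): the C7 methyl group is installed before the conjugate addition by the chemistry of steps 4 and 5. I2/pyridine gives the iodo enone ester F12, and MeZnCl with Pd(PPh3)4 gives the methyl enone ester F13. Addition of the cuprate from 19 (accelerated by Me3SiCl) followed by protonation then has to deliver only the alkenyl group, and C7 settles trans under thermodynamic control to give 21.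

**Step 12.** Dealkylation may be incomplete, or prolonged heating may slowly degrade the material. Fallback (sets out from 24, comes back at 25): a reduction–oxidation detour. LiAlH4 reduces both carbonyl groups (hydride is small enough for the neopentyl ester) to the diol F14, Dess–Martin periodinane oxidises both alcohols to the keto aldehyde F15, and NaClO2/NaH2PO4/2-methylbut-2-ene oxidises the aldehyde to 25.

## Further compounds

F1 | step 10 | ethyl (2E,4E)-3-ethyl-5-phenylpenta-2,4-dienoate | CCOC(=O)/C=C(CC)/C=C/c1ccccc1
F2 | step 10 | (2E,4E)-3-ethyl-5-phenylpenta-2,4-dien-1-ol | OC/C=C(CC)/C=C/c1ccccc1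
F3 | step 10 | (2E,4E)-3-ethyl-5-phenylpenta-2,4-dien-1-yl butanoate | CCCC(=O)OC/C=C(CC)/C=C/c1ccccc1
F4 | step 10 | silyl enol ether adduct of F3 and 9 | CCC(C(=O)OC/C=C(CC)/C=C/c1ccccc1)[C@H]1[C@H](O[Si](C)(C)C(C)(C)C)CC(O[Si](CC)(CC)CC)=C1C
F5 | step 10 | silyloxy keto acid with vinyl and styryl groups on C3 (C9 epimers) | C=C[C@](/C=C/c1ccccc1)(CC)[C@@](CC)(C(=O)O)[C@H]1[C@H](O[Si](C)(C)C(C)(C)C)CC(=O)C1C
F6 | step 10 | enone methyl ester with vinyl and styryl groups on C3 | C=C[C@](/C=C/c1ccccc1)(CC)[C@@](CC)(C(=O)OC)[C@H]1C=CC(=O)[C@@H]1C
F7 | step 10 | styryl triene, the 5-phenyl analogue of 21 | C=C[C@](/C=C/c1ccccc1)(CC)[C@@](CC)(C(=O)OC)[C@H]1[C@H](C(=C)CC)[C@@H](C)C(=O)[C@@H]1C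
F8 | step 7 | (2E)-3-ethylpenta-2,4-dien-1-yl 2-[(1S,2S,5R)-5-{[tert-butyl(dimethyl)silyl]oxy}-2-methyl-3-oxocyclopentyl]butanoate | CCC(C(=O)OC/C=C(CC)/C=C)[C@H]1[C@H](O[Si](C)(C)C(C)(C)C)CC(=O)[C@H]1C
F9 | step 6 | 1,1-bis[(triethylsilyl)oxy]but-1-ene | CCC=C(O[Si](CC)(CC)CC)O[Si](CC)(CC)CC
F10 | step 6 | triethylsilyl 2-[(1R,5R)-5-{[tert-butyl(dimethyl)silyl]oxy}-2-methyl-3-[(triethylsilyl)oxy]cyclopent-2-en-1-yl]butanoate | CCC(C(=O)O[Si](CC)(CC)CC)[C@H]1[C@H](O[Si](C)(C)C(C)(C)C)CC(O[Si](CC)(CC)CC)=C1C
F11 | step 6 | 2-[(1R,5R)-5-{[tert-butyl(dimethyl)silyl]oxy}-2-methyl-3-[(triethylsilyl)oxy]cyclopent-2-en-1-yl]butanoic acid | CCC(C(=O)O)[C@H]1[C@H](O[Si](C)(C)C(C)(C)C)CC(O[Si](CC)(CC)CC)=C1C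
F12 | step 9 | methyl (2S)-3-ethenyl-2,3-diethyl-2-[(1R,5R)-3-iodo-5-methyl-4-oxocyclopent-2-en-1-yl]pent-4-enoate | C=CC(CC)(C=C)[C@@](CC)(C(=O)OC)[C@H]1C=C(I)C(=O)[C@@H]1C
F13 | step 9 | methyl (2S)-3-ethenyl-2,3-diethyl-2-[(1S,5R)-3,5-dimethyl-4-oxocyclopent-2-en-1-yl]pent-4-enoate | C=CC(CC)(C=C)[C@@](CC)(C(=O)OC)[C@H]1C=C(C)C(=O)[C@@H]1C
F14 | step 12 | diol from reduction of 24 (C8 carbinol epimers) | CCC1=C[C@](/C=C/c2ccccc2)(CC)[C@@](CC)(CO)[C@H]2[C@H]1[C@@H](C)C(O)[C@@H]2C
F15 | step 12 | keto aldehyde corresponding to 25 | CCC1=C[C@](/C=C/c2ccccc2)(CC)[C@@](CC)(C=O)[C@H]2[C@H]1[C@@H](C)C(=O)[C@@H]2C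
A1 | alternative 1 | (3E,6E)-2,8-diethyl-4,6-dimethylnona-1,3,6,8-tetraen-5-one | C=C(CC)/C=C(C)/C(=O)/C(C)=C/C(CC)=C
A2 | alternative 1 | (2R,3S,4S,5R)-3,4-di(but-1-en-2-yl)-2,5-dimethylcyclopentan-1-one | CCC(=C)[C@H]1[C@H](C(=C)CC)[C@@H](C)C(=O)[C@@H]1C
A3 | alternative 2 | diazoketone on the C5 side chain of the complete ring A | CCC1=C[C@](/C=C/c2ccccc2)(CC)[C@@](CC)(C(=O)OC)[C@@H](C1)[C@@H](C)C(=O)C=[N+]=[N-]
A4 | alternative 2 | trans-fused bicyclic keto ester lacking the C7 methyl group | CCC1=C[C@](/C=C/c2ccccc2)(CC)[C@@](CC)(C(=O)OC)[C@H]2[C@H]1CC(=O)[C@@H]2C
A5 | alternative 3 | (6R)-8-(1-ethoxyethenyl)-6-methyl-1,4-dioxaspiro[4.4]non-7-ene | CCOC(=C)C1=C[C@@H](C)C2(OCCO2)C1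
A6 | alternative 3 | 2,3-diethylmaleic anhydride | CCC1=C(CC)C(=O)OC1=O
A7 | alternative 3 | tricyclic anhydride adduct with the enol ether at C1 | CCOC1=C2CC3(OCCO3)[C@H](C)[C@H]2[C@]4(CC)C(=O)OC(=O)[C@]4(CC)C1
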